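**Plan**
Retrosynthesis: the two N–Si bonds are cut first, then the pyran ring (O1–C2 and C4–C4a, i.e. 3-methylbut-2-enal on a hydroquinone), then the C6–O bond (para-oxidation of a phenol).
The central benzene ring is then cut at C8a–C8, C6–C7 and C8a–C4a into an indolylcyclobutenone (C8a, C4a, C5, C6) and an indolyl methyl ynol ether (C8, C7), both traced to 3-bromo-1-(triisopropylsilyl)indole.
Enabling feature: on the benzene ring of the chromene the C7 methoxy and the C8a oxygen are meta, with the C8 indolyl between them. This is a resorcinol monoether, the pattern a vinylketene/alkoxyalkyne benzannulation delivers, and it leaves C4a (ortho) and C6 (para) to the C8a oxygen free.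
Forward order: benzene ring (step 6), C6 oxygen (steps 7 and 8), pyran ring (step 9), desilylation (step 10).
The target is achiral, so no stereocentre has to be set.

Key step: step 6

Assumption: 3-bromo-1-(triisopropylsilyl)indole is taken as a catalogue compound; both indoles stay N-silylated to the end, which blocks N–H and C2 reactivity and tempers the donor strength of the indole.

**Step 1**
Reactants: 1 3-bromo-1-(triisopropylsilyl)indole; 2 trimethylsilylacetylene
Product: 3 1-(triisopropylsilyl)-3-[(trimethylsilyl)ethynyl]indole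
Conditions: Pd(PhCN)2Cl2 (3 mol %), [(t-Bu)3PH]BF4 (6 mol %), CuI (2 mol %), i-Pr2NH, dioxane, rt → 50 °C
Reagents that add atoms: none
Why: Sonogashira coupling, in which the bulky electron-rich phosphine should allow oxidative addition into the electron-rich 3-bromoindole at mild temperature.

**Step 2**
Reactants: 3 1-(triisopropylsilyl)-3-[(trimethylsilyl)ethynyl]indole
Product: 4 3-ethynyl-1-(triisopropylsilyl)indole
Conditions: K2CO3 (0.2 equiv), MeOH/THF, 0 °C → rt
Reagents that add atoms: none
Why: Methoxide-catalysed protodesilylation, in which the C(sp)–SiMe3 bond should cleave much faster than the hindered N–Si(i-Pr)3 bond.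

**Step 3**
Reactants: 4 3-ethynyl-1-(triisopropylsilyl)indole; 5 trichloroacetyl chloride
Product: 7 4,4-dichloro-3-[1-(triisopropylsilyl)indol-3-yl]cyclobut-2-en-1-one, via dichloroketene 6 (not isolated)
Conditions: activated Zn dust, Et2O/DME, slow addition of 5, 25–35 °C
Reagents that add atoms: none
Why: Zinc dechlorination of the acid chloride generates dichloroketene, which should undergo the usual regioselective ketene–alkyne [2+2] cycloaddition (terminal alkyne carbon to the ketene carbonyl carbon), faster at the electron-rich alkyne than at the silyl-shielded indole C2=C3 bond.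

**Step 4**
Reactants: 7 4,4-dichloro-3-[1-(triisopropylsilyl)indol-3-yl]cyclobut-2-en-1-one
Product: 8 3-[1-(triisopropylsilyl)indol-3-yl]cyclobut-2-en-1-one
Conditions: Zn dust, TMEDA, AcOH, EtOH, 0 °C → rt
Reagents that add atoms: none
Why: Reductive dechlorination of an α,α-dichloroketone by zinc under amine/acetic acid buffering, the standard second half of the dichloroketene route to 3-substituted cyclobutenones.

**Step 5**
Reactants: 9 chloroacetaldehyde dimethyl acetal (2-chloro-1,1-dimethoxyethane); 1 3-bromo-1-(triisopropylsilyl)indole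
Product: 12 3-(methoxyethynyl)-1-(triisopropylsilyl)indole, via lithium methoxyacetylide 10 (not isolated), via methoxyethynylzinc chloride 11 (not isolated)
Conditions: LiNEt2 (3 equiv per 9, from n-BuLi and Et2NH), THF, 0 °C; ZnCl2, 0 °C; then 1, Pd(P(t-Bu)3)2 (3 mol %), rt; basic alumina for purification
Reagents that add atoms: none
Why: Twofold elimination (methanol, then HCl) and deprotonation give the lithium alkoxyacetylide, and after transmetalation to zinc a Negishi coupling of the alkoxyethynylzinc chloride with the aryl bromide on a zerovalent palladium catalyst should give the aryl ynol ether.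

**Step 6**
Reactants: 8 3-[1-(triisopropylsilyl)indol-3-yl]cyclobut-2-en-1-one; 12 3-(methoxyethynyl)-1-(triisopropylsilyl)indole
Product: 17 3-methoxy-2,5-bis[1-(triisopropylsilyl)indol-3-yl]phenol, via vinylketene 13 (not isolated), via 4-vinylcyclobutenone 14 (not isolated), via dienylketene 15 (not isolated), via cyclohexa-2,4-dienone 16 (not isolated)
Conditions: 12 (1.3 equiv), degassed PhMe, 80 °C then 110 °C, sealed tube, Ar
Reagents that add atoms: none
Why: Thermal 4π electrocyclic opening of 8 gives vinylketene 13, whose ketene C=C adds to the ynol ether in a [2+2] cycloaddition that forms C8a–C8 and C6–C7 in the 4-vinylcyclobutenone 14; a second 4π opening gives dienylketene 15, which closes to dienone 16 and tautomerises to phenol 17. This is the Danheiser benzannulation of cyclobutenones with alkoxyalkynes, the known route to resorcinol monoethers. The benzene ring is the only ring kept and closes by a thermal disrotatory 6π electrocyclisation that makes the C8a–C4a bond, whereas the four-membered ring of 14 is formed by the ketene–alkyne cycloaddition and opened again. No stereocentre survives, because the sp3 carbons of 14 and 16 become planar on aromatisation. The step needs one regiochemistry in the [2+2] event: the alkyne carbon β to oxygen, which carries the indolyl group, must bond to the ketene carbonyl carbon, and the direct oxygen lone-pair polarisation of the ynol ether should secure this while N-silylation tempers the competing donor effect of the indole. A methyl ynol ether is used because it has no β-hydrogen and so cannot fragment by a retro-ene reaction at the reaction temperature.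

**Step 7**
Reactants: 17 3-methoxy-2,5-bis[1-(triisopropylsilyl)indol-3-yl]phenol
Product: 18 3-methoxy-2,5-bis[1-(triisopropylsilyl)indol-3-yl]cyclohexa-2,5-diene-1,4-dione
Conditions: (KSO3)2NO (3 equiv), KH2PO4 (aq.), acetone/THF/H2O, 0 °C → rt
Reagents that add atoms: potassium nitrosodisulfonate, [K+].[K+].[O-]S(=O)(=O)N([O])S(=O)(=O)[O-]
Why: Teuber oxidation, in which one nitroxide radical abstracts the phenolic hydrogen and a second couples through oxygen at the free para carbon C6, so the para-quinone should form in preference to attack at the ortho carbon C4a and without touching the N-silyl indoles.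

**Step 8**
Reactants: 18 3-methoxy-2,5-bis[1-(triisopropylsilyl)indol-3-yl]cyclohexa-2,5-diene-1,4-dione
Product: 19 3-methoxy-2,5-bis[1-(triisopropylsilyl)indol-3-yl]benzene-1,4-diol
Conditions: Na2S2O4 (aq.), THF/H2O, rt, Ar; used crude at once
Reagents that add atoms: none
Why: Two-electron dithionite reduction of a para-quinone to its hydroquinone, which is carried forward without purification because it should reoxidise readily in air.

**Step 9**
Reactants: 19 3-methoxy-2,5-bis[1-(triisopropylsilyl)indol-3-yl]benzene-1,4-diol; 20 3-methylbut-2-enal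
Product: 23 7-methoxy-2,2-dimethyl-5,8-bis[1-(triisopropylsilyl)indol-3-yl]-2H-chromen-6-ol, via 2-phenyl-4H-1,3,2-benzodioxaborin 21 (not isolated), via ortho-quinone methide 22 (not isolated)
Conditions: PhB(OH)2 (1.2 equiv), AcOH (0.3 equiv), PhMe, reflux, Dean–Stark, Ar
Reagents that add atoms: none
Why: Phenylboronic acid-templated ortho-condensation of a phenol with an enal followed by thermal fragmentation to the ortho-quinone methide and oxa-6π electrocyclisation (2H-chromene synthesis); only the C8a hydroxyl has a free ortho carbon (C4a, also para to the methoxy group), so the doubly flanked C6 hydroxyl cannot annulate, and the boronic acid is returned on work-up.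

**Step 10**
Reactants: 23 7-methoxy-2,2-dimethyl-5,8-bis[1-(triisopropylsilyl)indol-3-yl]-2H-chromen-6-ol
Product: 24 kumbicin C
Conditions: Bu4NF (2.5 equiv), AcOH (2.5 equiv), THF, 0 °C → rt
Reagents that add atoms: none
Why: Fluoride-induced cleavage of the two labile N–Si bonds, buffered with acetic acid so that the electron-rich 6-hydroxychromene is not held as an air-sensitive phenoxide.

**Compound list**
1 | 3-bromo-1-(triisopropylsilyl)indole | Brc1cn([Si](C(C)C)(C(C)C)C(C)C)c2ccccc12 | starting material
2 | trimethylsilylacetylene | C#C[Si](C)(C)C | starting material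
3 | 1-(triisopropylsilyl)-3-[(trimethylsilyl)ethynyl]indole | C[Si](C)(C)C#Cc1cn([Si](C(C)C)(C(C)C)C(C)C)c2ccccc12 | intermediate
4 | 3-ethynyl-1-(triisopropylsilyl)indole | C#Cc1cn([Si](C(C)C)(C(C)C)C(C)C)c2ccccc12 | intermediate
5 | trichloroacetyl chloride | ClC(=O)C(Cl)(Cl)Cl | starting material
6 | dichloroketene (not isolated) | ClC(Cl)=C=O | intermediate
7 | 4,4-dichloro-3-[1-(triisopropylsilyl)indol-3-yl]cyclobut-2-en-1-one | O=C1C=C(c2cn([Si](C(C)C)(C(C)C)C(C)C)c3ccccc23)C1(Cl)Cl | intermediate
8 | 3-[1-(triisopropylsilyl)indol-3-yl]cyclobut-2-en-1-one | O=C1CC(c2cn([Si](C(C)C)(C(C)C)C(C)C)c3ccccc23)=C1 | intermediate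
9 | chloroacetaldehyde dimethyl acetal (2-chloro-1,1-dimethoxyethane) | COC(CCl)OC | starting material
10 | lithium methoxyacetylide (not isolated) | [Li]C#COC | intermediate
11 | methoxyethynylzinc chloride (not isolated) | COC#C[Zn]Cl | intermediate
12 | 3-(methoxyethynyl)-1-(triisopropylsilyl)indole | COC#Cc1cn([Si](C(C)C)(C(C)C)C(C)C)c2ccccc12 | intermediate
13 | 3-[1-(triisopropylsilyl)indol-3-yl]buta-1,3-dien-1-one (vinylketene; not isolated) | C=C(C=C=O)c1cn([Si](C(C)C)(C(C)C)C(C)C)c2ccccc12 | intermediate
14 | 3-methoxy-2-[1-(triisopropylsilyl)indol-3-yl]-4-{1-[1-(triisopropylsilyl)indol-3-yl]ethenyl}cyclobut-2-en-1-one (racemic; not isolated) | COC1=C(c2cn([Si](C(C)C)(C(C)C)C(C)C)c3ccccc23)C(=O)C1C(=C)c1cn([Si](C(C)C)(C(C)C)C(C)C)c2ccccc12 | intermediate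
15 | (3E)-3-methoxy-2,5-bis[1-(triisopropylsilyl)indol-3-yl]hexa-1,3,5-trien-1-one (dienylketene; ketene carbon and vinyl group cis; not isolated) | O=C=C(c1cn([Si](C(C)C)(C(C)C)C(C)C)c2ccccc12)/C(OC)=C\C(=C)c1cn([Si](C(C)C)(C(C)C)C(C)C)c2ccccc12 | intermediate
16 | 3-methoxy-2,5-bis[1-(triisopropylsilyl)indol-3-yl]cyclohexa-2,4-dien-1-one (not isolated) | COC1=C(c2cn([Si](C(C)C)(C(C)C)C(C)C)c3ccccc23)C(=O)CC(c2cn([Si](C(C)C)(C(C)C)C(C)C)c3ccccc23)=C1 | intermediate
17 | 3-methoxy-2,5-bis[1-(triisopropylsilyl)indol-3-yl]phenol | COc1cc(-c2cn([Si](C(C)C)(C(C)C)C(C)C)c3ccccc23)cc(O)c1-c1cn([Si](C(C)C)(C(C)C)C(C)C)c2ccccc12 | intermediate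
18 | 3-methoxy-2,5-bis[1-(triisopropylsilyl)indol-3-yl]cyclohexa-2,5-diene-1,4-dione | COC1=C(c2cn([Si](C(C)C)(C(C)C)C(C)C)c3ccccc23)C(=O)C=C(c2cn([Si](C(C)C)(C(C)C)C(C)C)c3ccccc23)C1=O | intermediate
19 | 3-methoxy-2,5-bis[1-(triisopropylsilyl)indol-3-yl]benzene-1,4-diol | COc1c(O)c(-c2cn([Si](C(C)C)(C(C)C)C(C)C)c3ccccc23)cc(O)c1-c1cn([Si](C(C)C)(C(C)C)C(C)C)c2ccccc12 | intermediate
20 | 3-methylbut-2-enal | CC(C)=CC=O | starting material
21 | 7-methoxy-4-(2-methylprop-1-en-1-yl)-2-phenyl-5,8-bis[1-(triisopropylsilyl)indol-3-yl]-4H-1,3,2-benzodioxaborin-6-ol (racemic; not isolated) | COc1c(O)c(-c2cn([Si](C(C)C)(C(C)C)C(C)C)c3ccccc23)c2c(c1-c1cn([Si](C(C)C)(C(C)C)C(C)C)c3ccccc13)OB(c1ccccc1)OC2C=C(C)C | intermediate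
22 | (6Z)-4-hydroxy-3-methoxy-6-(3-methylbut-2-en-1-ylidene)-2,5-bis[1-(triisopropylsilyl)indol-3-yl]cyclohexa-2,4-dien-1-one (ortho-quinone methide; not isolated) | COC1=C(c2cn([Si](C(C)C)(C(C)C)C(C)C)c3ccccc23)C(=O)/C(=C\C=C(C)C)C(c2cn([Si](C(C)C)(C(C)C)C(C)C)c3ccccc23)=C1O | intermediate
23 | 7-methoxy-2,2-dimethyl-5,8-bis[1-(triisopropylsilyl)indol-3-yl]-2H-chromen-6-ol | COc1c(O)c(-c2cn([Si](C(C)C)(C(C)C)C(C)C)c3ccccc23)c2c(c1-c1cn([Si](C(C)C)(C(C)C)C(C)C)c3ccccc13)OC(C)(C)C=C2 | intermediate
24 | kumbicin C, 5,8-di(1H-indol-3-yl)-7-methoxy-2,2-dimethyl-2H-chromen-6-ol | COc1c(O)c(-c2c[nH]c3ccccc23)c2c(c1-c1c[nH]c3ccccc13)OC(C)(C)C=C2 | target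

**Step count**
Total: 10 steps.
Longest linear sequence: 9 steps (1 → 3 → 4 → 7 → 8 → 17 → 18 → 19 → 23 → 24); step 5 is a one-step branch from 1 and 9.

**Steps most likely to fail**

Step 6. The hindered, indolyl-substituted ynol ether may trap the vinylketene too slowly, so that ketene dimerisation and acylation of the product phenol by the vinylketene compete; the [2+2] regiochemistry could also erode if indole donation rivals the oxygen polarisation. The fallback sets out from 1 and returns at 17, assembling the arene by cross-coupling on a purchased benzene core. Bromine–lithium exchange of 1 (t-BuLi, THF, −78 °C) should give 3-lithio-1-(triisopropylsilyl)indole F1. Quenching with 2-isopropoxy-4,4,5,5-tetramethyl-1,3,2-dioxaborolane should give 1-(triisopropylsilyl)-3-(4,4,5,5-tetramethyl-1,3,2-dioxaborolan-2-yl)indole F2. Twofold Suzuki–Miyaura coupling of F2 with 2,5-dibromo-1,3-dimethoxybenzene (Pd(OAc)2, SPhos, K3PO4, PhMe/H2O, 90 °C) should give 2,5-bis[1-(triisopropylsilyl)indol-3-yl]-1,3-dimethoxybenzene F3. Mono-demethylation of this symmetrical resorcinol dimethyl ether with NaSEt in DMF, where the first phenoxide protects the second ether, should deliver 17.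

Step 9. Carbon–carbon bond formation at the crowded C4a next to the C5 indolyl may be slow, leaving time for air reoxidation of the hydroquinone, acid-promoted loss of the N-silyl groups and alkylation of indole C2 by the enal. The fallback sets out from 19 and returns at 23. Copper-catalysed O-alkylation of the less hindered C8a hydroxyl with 3-chloro-3-methylbut-1-yne (CuCl2, DBU, MeCN, 0 °C) should give 2-methoxy-4-[(2-methylbut-3-yn-2-yl)oxy]-3,6-bis[1-(triisopropylsilyl)indol-3-yl]phenol F4. Heating F4 in xylene at 140 °C should bring about aromatic Claisen rearrangement to C4a, a 1,5-hydrogen shift and oxa-6π closure to 23.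

Step 5. Cross-coupling of the electron-rich bromoindole may lag behind homocoupling or decomposition of the alkynylzinc, and the electron-rich ynol ether may hydrate to the arylacetate ester during work-up or chromatography. The fallback sets out from 1 and returns at 12, building the alkyne by elimination instead of coupling. The 3-lithioindole F1 (from 1 as above) is acylated with N,2-dimethoxy-N-methylacetamide to give 2-methoxy-1-[1-(triisopropylsilyl)indol-3-yl]ethan-1-one F5. Enolisation and triflation (KN(SiMe3)2, PhNTf2, THF, −78 °C) should give (Z)-2-methoxy-1-[1-(triisopropylsilyl)indol-3-yl]ethenyl trifluoromethanesulfonate F6. Anti-elimination with KOt-Bu (THF, −78 → 0 °C) should give 12.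

**Further compounds**
F1 | step 6 | 3-lithio-1-(triisopropylsilyl)indole | [Li]c1cn([Si](C(C)C)(C(C)C)C(C)C)c2ccccc12
F2 | step 6 | 1-(triisopropylsilyl)-3-(4,4,5,5-tetramethyl-1,3,2-dioxaborolan-2-yl)indole | CC1(C)OB(OC1(C)C)c1cn([Si](C(C)C)(C(C)C)C(C)C)c2ccccc12
F3 | step 6 | 2,5-bis[1-(triisopropylsilyl)indol-3-yl]-1,3-dimethoxybenzene | COc1cc(-c2cn([Si](C(C)C)(C(C)C)C(C)C)c3ccccc23)cc(OC)c1-c1cn([Si](C(C)C)(C(C)C)C(C)C)c2ccccc12
F4 | step 9 | 2-methoxy-4-[(2-methylbut-3-yn-2-yl)oxy]-3,6-bis[1-(triisopropylsilyl)indol-3-yl]phenol | COc1c(O)c(-c2cn([Si](C(C)C)(C(C)C)C(C)C)c3ccccc23)cc(OC(C)(C)C#C)c1-c1cn([Si](C(C)C)(C(C)C)C(C)C)c2ccccc12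
F5 | step 5 | 2-methoxy-1-[1-(triisopropylsilyl)indol-3-yl]ethan-1-one | COCC(=O)c1cn([Si](C(C)C)(C(C)C)C(C)C)c2ccccc12
F6 | step 5 | (Z)-2-methoxy-1-[1-(triisopropylsilyl)indol-3-yl]ethenyl trifluoromethanesulfonate | CO/C=C(\OS(=O)(=O)C(F)(F)F)c1cn([Si](C(C)C)(C(C)C)C(C)C)c2ccccc12
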